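The data are calculated with constants of no real substance, noise included.

A small charge of reagent, 0.900 equiv, has to serve starting material and 0.500 equiv of second substrate, less than the two together, so it is the limiting reagent, and I write its balance before choosing the next run.

| setting | eta | beta | flask |
|---|---|---|---|
| starting material | 0.23 M | 0.23 M | 0.23 M |
| second substrate | 0.50 equiv | 0.50 equiv | 0.500 equiv |
| reagent | 0.90 equiv | 0.90 equiv | 0.900 equiv |
| free catalyst | 0.34 mol% | 0.75 mol% | 0.5 mol% |
| remark | run made earlier | run made earlier |  |
| time |  |  | 10 min |

| run | time / min | target / % | starting material / % |
|---|---|---|---|
| eta | 0.333 | 18.9 | 80.3 |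
| eta | 0.667 | 33.1 | 64.4 |
| eta | 1.33 | 47.0 | 46.4 |
| eta | 3.00 | 46.9 | 37.7 |
| eta | 6.00 | 41.6 | 30.7 |
| beta | 0.333 | 35.9 | 62.8 |
| beta | 0.667 | 50.7 | 46.3 |
| beta | 1.33 | 51.3 | 40.4 |
| beta | 3.00 | 48.0 | 36.5 |
| beta | 6.00 | 41.9 | 31.3 |

(standard deviation of a reading: 0.3 percentage points)

- in percentages every species weighs as the starting material in it: one side product counts as two
- the analysis behind the earlier runs scatters by 0.3 percentage points, standard deviation
- candidate steps: starting material + free catalyst <-> catalyst intermediate A; reagent + catalyst intermediate A -> free catalyst + target; second substrate + free catalyst <-> catalyst intermediate B; reagent + catalyst intermediate B -> free catalyst + second product; starting material + target -> side product; reagent + target -> over-reaction product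

Each target made costs one reagent. Side product consumes one target and one starting material and counts two in percent, so, with over-reaction product neglected, target made in total is half the sum of the target present and the starting material consumed. In the beta run, this sum stays flat from 1.33 min to 6.00 min, averaging 55.5%, and the last eta reading gives 55.4%. I take that plateau as the whole reagent charge, so target received 61.7% of the reagent and second product the rest. Second product then took 69.0% of the second substrate, while 55.5% of the starting material went to target. If each substrate turns over in proportion to its own concentration at a fixed ratio, with the loss of starting material to side product neglected, the ratio of the logarithms of their unconverted fractions is constant, and I call it the selectivity factor 0.691.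

Both runs reach that plateau at different loadings, so I change the loading to 0.5 mol%, keep both other charges, and expect the same total. The peak should lie below it, as the highest beta reading, 51.3%, does.

- time up to 10 min at which target stands highest
- the amount of target, in percent of the starting material charged, at that time
- the first time at which target reaches 15%, in the same percent, in min

The forecast, holding that “time × loading is nearly constant”, gives 1.05 min, 50.5% and 0.18 min.

The flask gives 1.36 min, 51.2% and 0.168 min, so the peak comes later than forecast, by a factor of 1.30, while the other two values stand within tolerance.

    starting material + free catalyst ⇌ catalyst intermediate A (K = 6.35 M⁻¹, k = 1120 M⁻¹ min⁻¹)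
    reagent + catalyst intermediate A → free catalyst + target (k = 11300 M⁻¹ min⁻¹)
    second substrate + free catalyst ⇌ catalyst intermediate B (K = 6.03 M⁻¹, k = 1970 M⁻¹ min⁻¹)
    reagent + catalyst intermediate B → free catalyst + second product (k = 10400 M⁻¹ min⁻¹)
    starting material + target → side product (k = 0.563 M⁻¹ min⁻¹)
    reagent + target → over-reaction product (k = 0.101 M⁻¹ min⁻¹)

At 0.341 min in the flask, reagent is used 1.6 times as fast through catalyst intermediate A as through catalyst intermediate B. At 10.0 min, with reagent at 0% and second product at 0.0794 M, the flask's target share is 61.6%. For the neighbour flask with 0.850 equiv of second substrate, I put the selectivity factor 0.691 into the reagent balance and take one Newton step from a guess of 0.5 for the unconverted fraction of second substrate, which gives 44.5%, hence 42.8% target made in total. That neighbour flask computes to 42.6% as target plus half the side product at 10.0 min, with a best of 39.7%.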